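**Retrosynthetic overview**
1. Numbering as in a 9,10-seco-ent-kaurane: ring A = cyclohexane C-1 to C-5 and C-10; ring B = γ-lactone (C-4, C-5, C-6, O, C-19); rings C and D = the bicyclo[3.2.1]octenone (C-8, C-9, C-11 to C-16); C-7 = the CH2 link.
2. Ring A is opened last, across C-3–C-4 and C-5–C-10, to butenolide 19 and the 2-silyloxy diene 21 (Diels–Alder). The diene oxygen, a C-1 carbonyl after hydrolysis, is a temporary activating group: it sets the regiochemistry, lets C-10 be hydroxylated, and is then removed through the tosylhydrazone.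
3. Feature that makes this possible: the C-4=C-5 double bond of ring B, conjugated with the lactone carbonyl C-19 (methyl on C-4, hydrogen on C-5), its two faces differentiated by the C-7 substituent on C-6.
4. Ring B comes from aldehyde 13 by reagent-controlled vinylation, methacrylation and ring-closing metathesis; ring D from an intramolecular aldol addition of the C-8 enolate to a 2-substituted acrolein on C-13; ring C from an organocatalytic Michael addition followed by aldol condensation.
5. Order of ring formation: ring C (step 2), ring D (step 6), ring B (step 12), ring A (step 15); the ring C ketone is masked as a dioxolane from step 13 to step 19.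

Key step: step 15

Assumption: the sense of induction of the prolinol ether catalyst (step 1) and of the sulfonamide ligand (step 10) is taken from the usual shielding models; should either be reversed, the other enantiomer of that catalyst or ligand is used.

**Step 1**
Reactants: 1 pent-4-enal; 2 but-3-en-2-one
Product: 3 (2R)-5-oxo-2-(prop-2-en-1-yl)hexanal
Conditions: (R)-2-[methoxy(diphenyl)methyl]pyrrolidine (5 mol %), ethyl 3,4-dihydroxybenzoate (20 mol %), neat, 4 °C
Reagents that add atoms: none
Why: Enamine-catalysed Michael addition of the aldehyde to the vinyl ketone, in which the diarylmethyl group of the catalyst shields one face of the E-enamine and so sets the only stereocenter (the later C-13).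

**Step 2**
Reactants: 3 (2R)-5-oxo-2-(prop-2-en-1-yl)hexanal
Product: 4 (4R)-4-(prop-2-en-1-yl)cyclohex-2-en-1-one
Conditions: KOH (0.1 M aq), n-Bu4NOH (cat.), THF/Et2O, reflux
Reagents that add atoms: none
Why: Intramolecular aldol condensation (Robinson-type ring closure) of the methyl ketone onto the aldehyde closes ring C, and cyclisation with dehydration should outrun enolisation of the α-branched aldehyde so that the stereocenter survives as the γ-carbon of the enone.

**Step 3**
Reactants: 4 (4R)-4-(prop-2-en-1-yl)cyclohex-2-en-1-one; 5 tert-butyl(2-iodoethoxy)dimethylsilane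
Product: 6 (4S,6R)-6-{2-[(tert-butyldimethylsilyl)oxy]ethyl}-4-(prop-2-en-1-yl)cyclohex-2-en-1-one
Conditions: LiN(i-Pr)2, THF, −78 °C; then 5, hexamethylphosphoramide, −78 → −25 °C
Reagents that add atoms: none
Why: Kinetic α'-deprotonation gives the cross-conjugated enolate, which is alkylated by the primary iodide (SN2); the trans isomer should predominate, but the configuration at this carbon is erased again in step 6.

**Step 4**
Reactants: 6 alkylated enone
Product: 8 2-[(1R,5R)-5-{2-[(tert-butyldimethylsilyl)oxy]ethyl}-4-oxocyclohex-2-en-1-yl]acetaldehyde, via secondary ozonide 7 (not isolated)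
Conditions: O3 (1 equiv), CH2Cl2, −78 °C; then Me2S, −78 °C → rt
Reagents that add atoms: ozone, [O-][O+]=O
Why: Ozonolysis with reductive work-up, in which the electron-rich terminal alkene reacts much faster than the electron-poor enone double bond.

**Step 5**
Reactants: 8 keto aldehyde
Product: 9 2-[(1S,5R)-5-{2-[(tert-butyldimethylsilyl)oxy]ethyl}-4-oxocyclohex-2-en-1-yl]prop-2-enal
Conditions: CH2=NMe2+ I− (Eschenmoser's salt), Et3N, CH2Cl2, rt
Reagents that add atoms: N,N-dimethylmethyleneiminium iodide, C=[N+](C)C.[I-]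
Why: Mannich reaction at the aldehyde α-carbon followed by β-elimination of dimethylamine (α-methylenation) gives the 2-substituted acrolein, the ketone being much slower to enolise under these conditions.

**Step 6**
Reactants: 9 keto enal
Product: 10 (1R,5S,7R)-1-{2-[(tert-butyldimethylsilyl)oxy]ethyl}-7-hydroxy-6-methylidenebicyclo[3.2.1]oct-3-en-2-one
Conditions: LiN(SiMe3)2, THF, −78 → −40 °C; AcOH, −78 °C
Reagents that add atoms: none
Why: Intramolecular aldol addition (5-exo-trig onto the non-enolisable aldehyde) of the kinetic α'-enolate closes ring D; the bridge can form only on the ring face that carries the acrolein unit, which fixes the quaternary C-8, while the lithium-chelated closed transition state holds the aldehyde oxygen syn to the enolate oxygen and so places the C-15 hydroxyl on the side of the ketone bridge.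

**Step 7**
Reactants: 10 bicyclic hydroxy enone
Product: 11 (1R,5S,7R)-1-{2-[(tert-butyldimethylsilyl)oxy]ethyl}-6-methylidene-2-oxobicyclo[3.2.1]oct-3-en-7-yl acetate
Conditions: Ac2O, 4-(dimethylamino)pyridine (cat.), pyridine, CH2Cl2, 0 °C → rt
Reagents that add atoms: acetic anhydride, CC(=O)OC(C)=O
Why: Nucleophile-catalysed acylation of the secondary alcohol; with a quaternary α-carbon the β-acetoxy ketone can neither eliminate nor undergo retro-aldol cleavage.

**Step 8**
Reactants: 11 silyl ether acetate
Product: 12 (1R,5S,7R)-1-(2-hydroxyethyl)-6-methylidene-2-oxobicyclo[3.2.1]oct-3-en-7-yl acetate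
Conditions: HF·pyridine, pyridine, THF, 0 °C
Reagents that add atoms: none
Why: Fluoride-mediated cleavage of the primary silyl ether, to which the acetate and the enone are inert.

**Step 9**
Reactants: 12 primary alcohol
Product: 13 (1R,5S,7R)-6-methylidene-2-oxo-1-(2-oxoethyl)bicyclo[3.2.1]oct-3-en-7-yl acetate
Conditions: Dess–Martin periodinane, CH2Cl2, 0 °C → rt
Reagents that add atoms: none
Why: Mild hypervalent-iodine oxidation of the primary alcohol to the aldehyde without touching the acetate or the alkenes.

**Step 10**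
Reactants: 13 aldehyde; 14 bromoethene
Product: 15 (1R,5S,7R)-1-[(2R)-2-hydroxybut-3-en-1-yl]-6-methylidene-2-oxobicyclo[3.2.1]oct-3-en-7-yl acetate
Conditions: 14 (THF solution), CrCl2, NiCl2 (cat.), (S)-N-[2-(4-isopropyl-4,5-dihydro-1,3-oxazol-2-yl)-6-methylphenyl]methanesulfonamide, Et3N, THF, rt
Reagents that add atoms: none
Why: Nozaki–Hiyama–Kishi vinylation, selective for the aldehyde over the hindered ketone and the acetate; the chiral sulfonamide ligand on chromium sets the new carbinol center (C-6) by reagent control, the ring stereocenters being too remote to interfere.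

**Step 11**
Reactants: 15 allylic alcohol; 16 2-methylprop-2-enoyl chloride
Product: 17 (2R)-1-[(1R,5S,7R)-7-acetoxy-6-methylidene-2-oxobicyclo[3.2.1]oct-3-en-1-yl]but-3-en-2-yl 2-methylprop-2-enoate
Conditions: Et3N, 4-(dimethylamino)pyridine (cat.), CH2Cl2, 0 °C
Reagents that add atoms: none
Why: Acylation of the secondary allylic alcohol by the acid chloride, with no change at C-6.

**Step 12**
Reactants: 17 methacrylate ester
Product: 18 (1R,5S,7R)-6-methylidene-1-{[(2R)-4-methyl-5-oxo-2,5-dihydrofuran-2-yl]methyl}-2-oxobicyclo[3.2.1]oct-3-en-7-yl acetate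
Conditions: second-generation Grubbs catalyst (5 mol %), CH2Cl2, 40 °C
Reagents that add atoms: none
Why: Ring-closing metathesis between the vinyl group and the methacrylate closes the α-methylbutenolide (ring B) with loss of ethene, the hindered exocyclic methylene and the ring C alkene not competing.

**Step 13**
Reactants: 18 butenolide enone
Product: 19 1,3-dioxolane ketal of 18 at the ring C carbonyl
Conditions: Me3SiOCH2CH2OSiMe3, Me3SiOTf (cat.), CH2Cl2, −78 → −20 °C
Reagents that add atoms: 1,2-bis(trimethylsilyloxy)ethane, C[Si](C)(C)OCCO[Si](C)(C)C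
Why: Silyl-triflate-catalysed ketalisation masks the ring C carbonyl, which would otherwise compete as a dienophile and later as a hydrazone acceptor; the double bond cannot move out of place because its γ-carbon is a bridgehead.

**Step 14**
Reactants: 20 pent-1-en-3-one
Product: 21 (Z)-trimethyl(penta-1,3-dien-3-yloxy)silane
Conditions: Me3SiOTf, Et3N, Et2O, 0 °C
Reagents that add atoms: trimethylsilyl trifluoromethanesulfonate, C[Si](C)(C)OS(=O)(=O)C(F)(F)F
Why: Soft enolisation and O-silylation of the ethyl ketone gives the 2-silyloxy diene, the Z-enol ether being the expected major isomer.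

**Step 15**
Reactants: 19 butenolide ketal; 21 silyloxy diene
Product: 23 ring A ketone (C-1 carbonyl), via cycloadduct silyl enol ether 22 (not isolated)
Conditions: 21 (5 equiv), 2,6-di-tert-butyl-4-methylphenol (cat.), toluene, 175 °C, sealed tube; then citric acid (aq), THF, 0 °C
Reagents that add atoms: none
Why: Thermal normal-electron-demand Diels–Alder cycloaddition (concerted, asynchronous) between the C-4=C-5 double bond of the butenolide, polarised by the lactone carbonyl C-19, and the 2-silyloxy diene, whose methyl-bearing nucleophilic terminus (the later C-10) bonds to the β-carbon C-5 while its CH2 terminus bonds to C-4; mild acid then hydrolyses enol ether 22 to the C-1 ketone. The closest known reactions are Diels–Alder additions of 2-silyloxy dienes to 5-substituted 3-methylfuran-2(5H)-ones, which give cis-fused lactones with an angular methyl group. Ring A is closed in the intermolecular [4+2] mode, C-3–C-4 and C-5–C-10 being formed suprafacially in one event. C-4 (quaternary) and C-5 are set together: the cis ring fusion follows from the geometry of the ring alkene, and the diene adds to the face opposite the C-7 substituent on C-6, which fixes both centers relative to C-6; the configuration formed at C-10 (endo addition should place the methyl cis to the lactone) is immaterial because this center is planarised in step 16. The step needs regioselectivity, secured by the silyloxy group at C-1 (para to the lactone carbonyl), facial selectivity, secured by the C-6 substituent, and chemoselectivity, secured by the dioxolane, which leaves the butenolide as the only electron-poor alkene. The silyloxy oxygen is a temporary activating group, used again in step 16 and removed in steps 17 and 18.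

**Step 16**
Reactants: 23 ring A ketone
Product: 24 α-hydroxy ketone (C-10 hydroxyl, C-1 carbonyl)
Conditions: O2 (1 atm), Cs2CO3 (20 mol %), P(OEt)3, DMSO, rt
Reagents that add atoms: dioxygen, O=O
Why: Base-catalysed autoxidation of the ketone at its tertiary α-carbon with in situ phosphite reduction of the hydroperoxide; oxygen adds to the C-1/C-10 enolate on the convex face of the cis-fused bicycle, anti to the lactone carbon C-6 on the neighbouring C-5, which sets C-10 (hydroxyl cis to H-5, methyl cis to the lactone).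

**Step 17**
Reactants: 24 α-hydroxy ketone
Product: 25 4-methylbenzenesulfonylhydrazone of 24
Conditions: TsNHNH2, MeOH, 50 °C
Reagents that add atoms: 4-methylbenzenesulfonohydrazide, Cc1ccc(cc1)S(=O)(=O)NN
Why: Condensation of the only free ketone with the sulfonyl hydrazide, the dioxolane keeping the ring C carbonyl out of the reaction.

**Step 18**
Reactants: 25 tosylhydrazone
Product: 27 dioxolane-protected target (C-1 as CH2), via N-boryl tosylhydrazine 26 (not isolated)
Conditions: catecholborane, CHCl3, 0 °C → rt; then NaOAc·3H2O, 60 °C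
Reagents that add atoms: none
Why: Tosylhydrazone reduction (Caglioti-type, catecholborane variant): hydride adds to the C=N bond, acetate then releases sulfinate and the resulting diazene loses N2, turning C-1 into CH2 without affecting the alkenes, the esters or the adjacent tertiary alcohol.

**Step 19**
Reactants: 27 dioxolane-protected target
Product: 28 CNP0172716.1
Conditions: pyridinium p-toluenesulfonate, THF/H2O, 45 °C
Reagents that add atoms: water, O
Why: Mild acid hydrolysis of the dioxolane regenerates the conjugated ketone of ring C and completes the target.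

**Compound list**
1 | pent-4-enal | C=CCCC=O | starting material
2 | but-3-en-2-one | CC(=O)C=C | starting material
3 | (2R)-5-oxo-2-(prop-2-en-1-yl)hexanal | C=CC[C@H](C=O)CCC(C)=O | intermediate
4 | (4R)-4-(prop-2-en-1-yl)cyclohex-2-en-1-one | C=CC[C@@H]1C=CC(=O)CC1 | intermediate
5 | tert-butyl(2-iodoethoxy)dimethylsilane | CC(C)(C)[Si](C)(C)OCCI | starting material
6 | (4S,6R)-6-{2-[(tert-butyldimethylsilyl)oxy]ethyl}-4-(prop-2-en-1-yl)cyclohex-2-en-1-one (trans isomer shown; its C-6 epimer is equally usable) | C=CC[C@@H]1C=CC(=O)[C@@H](CCO[Si](C)(C)C(C)(C)C)C1 | intermediate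
7 | 3-{[(1R,5R)-5-{2-[(tert-butyldimethylsilyl)oxy]ethyl}-4-oxocyclohex-2-en-1-yl]methyl}-1,2,4-trioxolane | C1OC(C[C@@H]2C=CC(=O)[C@@H](CCO[Si](C)(C)C(C)(C)C)C2)OO1 | intermediate (not isolated)
8 | 2-[(1R,5R)-5-{2-[(tert-butyldimethylsilyl)oxy]ethyl}-4-oxocyclohex-2-en-1-yl]acetaldehyde | O=CC[C@@H]1C=CC(=O)[C@@H](CCO[Si](C)(C)C(C)(C)C)C1 | intermediate
9 | 2-[(1S,5R)-5-{2-[(tert-butyldimethylsilyl)oxy]ethyl}-4-oxocyclohex-2-en-1-yl]prop-2-enal | C=C(C=O)[C@@H]1C=CC(=O)[C@@H](CCO[Si](C)(C)C(C)(C)C)C1 | intermediate
10 | (1R,5S,7R)-1-{2-[(tert-butyldimethylsilyl)oxy]ethyl}-7-hydroxy-6-methylidenebicyclo[3.2.1]oct-3-en-2-one | C=C1[C@@H]2C=CC(=O)[C@@](CCO[Si](C)(C)C(C)(C)C)(C2)[C@@H]1O | intermediate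
11 | (1R,5S,7R)-1-{2-[(tert-butyldimethylsilyl)oxy]ethyl}-6-methylidene-2-oxobicyclo[3.2.1]oct-3-en-7-yl acetate | C=C1[C@@H]2C=CC(=O)[C@@](CCO[Si](C)(C)C(C)(C)C)(C2)[C@@H]1OC(C)=O | intermediate
12 | (1R,5S,7R)-1-(2-hydroxyethyl)-6-methylidene-2-oxobicyclo[3.2.1]oct-3-en-7-yl acetate | C=C1[C@@H]2C=CC(=O)[C@@](CCO)(C2)[C@@H]1OC(C)=O | intermediate
13 | (1R,5S,7R)-6-methylidene-2-oxo-1-(2-oxoethyl)bicyclo[3.2.1]oct-3-en-7-yl acetate | C=C1[C@@H]2C=CC(=O)[C@@](CC=O)(C2)[C@@H]1OC(C)=O | intermediate
14 | bromoethene | C=CBr | starting material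
15 | (1R,5S,7R)-1-[(2R)-2-hydroxybut-3-en-1-yl]-6-methylidene-2-oxobicyclo[3.2.1]oct-3-en-7-yl acetate | C=C1[C@@H]2C=CC(=O)[C@@](C[C@@H](O)C=C)(C2)[C@@H]1OC(C)=O | intermediate
16 | 2-methylprop-2-enoyl chloride | CC(=C)C(Cl)=O | starting material
17 | (2R)-1-[(1R,5S,7R)-7-acetoxy-6-methylidene-2-oxobicyclo[3.2.1]oct-3-en-1-yl]but-3-en-2-yl 2-methylprop-2-enoate | C=C1[C@@H]2C=CC(=O)[C@@](C[C@@H](OC(=O)C(C)=C)C=C)(C2)[C@@H]1OC(C)=O | intermediate
18 | (1R,5S,7R)-6-methylidene-1-{[(2R)-4-methyl-5-oxo-2,5-dihydrofuran-2-yl]methyl}-2-oxobicyclo[3.2.1]oct-3-en-7-yl acetate | C=C1[C@@H]2C=CC(=O)[C@@](C[C@H]3OC(=O)C(C)=C3)(C2)[C@@H]1OC(C)=O | intermediate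
19 | 1,3-dioxolane ketal of 18 at the ring C carbonyl | C=C1[C@@H]2C=CC4(OCCO4)[C@@](C[C@H]3OC(=O)C(C)=C3)(C2)[C@@H]1OC(C)=O | intermediate
20 | pent-1-en-3-one | CCC(=O)C=C | starting material
21 | (Z)-trimethyl(penta-1,3-dien-3-yloxy)silane | C/C=C(\O[Si](C)(C)C)C=C | intermediate
22 | trimethylsilyl enol ether (C-1=C-2) of 23, the primary cycloadduct | C=C1[C@@H]2C=CC5(OCCO5)[C@@](C[C@H]3OC(=O)[C@]4(C)CC=C(O[Si](C)(C)C)[C@H](C)[C@H]34)(C2)[C@@H]1OC(C)=O | intermediate (not isolated)
23 | (1R,5S,7R)-1-{[(1R,3aR,7R,7aS)-3a,7-dimethyl-3,6-dioxooctahydro-2-benzofuran-1-yl]methyl}-6-methylidene-2-oxobicyclo[3.2.1]oct-3-en-7-yl acetate, ring C ketone as 1,3-dioxolane (the C-10 epimer expected from endo addition is shown; either epimer serves) | C=C1[C@@H]2C=CC5(OCCO5)[C@@](C[C@H]3OC(=O)[C@]4(C)CCC(=O)[C@H](C)[C@H]34)(C2)[C@@H]1OC(C)=O | intermediate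
24 | (1R,5S,7R)-1-{[(1R,3aR,7S,7aS)-7-hydroxy-3a,7-dimethyl-3,6-dioxooctahydro-2-benzofuran-1-yl]methyl}-6-methylidene-2-oxobicyclo[3.2.1]oct-3-en-7-yl acetate, ring C ketone as 1,3-dioxolane | C=C1[C@@H]2C=CC5(OCCO5)[C@@](C[C@H]3OC(=O)[C@]4(C)CCC(=O)[C@@](C)(O)[C@H]34)(C2)[C@@H]1OC(C)=O | intermediate
25 | 4-methylbenzenesulfonylhydrazone of 24 at the ring A ketone | C=C1[C@@H]2C=CC5(OCCO5)[C@@](C[C@H]3OC(=O)[C@]4(C)CCC(=NNS(=O)(=O)c6ccc(C)cc6)[C@@](C)(O)[C@H]34)(C2)[C@@H]1OC(C)=O | intermediate
26 | N-(1,3,2-benzodioxaborol-2-yl) tosylhydrazine formed from 25 by hydride addition at C-1 | C=C1[C@@H]2C=CC5(OCCO5)[C@@](C[C@H]3OC(=O)[C@]4(C)CCC(N(NS(=O)(=O)c6ccc(C)cc6)B7Oc8ccccc8O7)[C@@](C)(O)[C@H]34)(C2)[C@@H]1OC(C)=O | intermediate (not isolated)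
27 | (1R,5S,7R)-1-{[(1R,3aR,7R,7aS)-7-hydroxy-3a,7-dimethyl-3-oxooctahydro-2-benzofuran-1-yl]methyl}-6-methylidene-2-oxobicyclo[3.2.1]oct-3-en-7-yl acetate, ring C ketone as 1,3-dioxolane | C=C1[C@@H]2C=CC5(OCCO5)[C@@](C[C@H]3OC(=O)[C@]4(C)CCC[C@@](C)(O)[C@H]34)(C2)[C@@H]1OC(C)=O | intermediate
28 | (1R,5S,7R)-1-{[(1R,3aR,7R,7aS)-7-hydroxy-3a,7-dimethyl-3-oxooctahydro-2-benzofuran-1-yl]methyl}-6-methylidene-2-oxobicyclo[3.2.1]oct-3-en-7-yl acetate (CNP0172716.1) | C=C1[C@@H]2C=CC(=O)[C@@](C[C@H]3OC(=O)[C@]4(C)CCC[C@@](C)(O)[C@H]34)(C2)[C@@H]1OC(C)=O | target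

**Step count**
Total: 19 steps. Longest linear sequence: 18 steps (steps 1–13 and 15–19; step 14 prepares diene 21).

**Steps most likely to fail**

Step 15. The trisubstituted, α-methylated butenolide may be too poor a dienophile at temperatures the silyl dienol ether tolerates, so that the diene decomposes or oligomerises before it adds. The fallback sets out from 19 and comes back at 23. The diene is replaced by a much more reactive 1-amino-3-siloxy diene, at the cost of one extra unsaturation that is taken out again. Butan-2-one is condensed with N,N-dimethylformamide dimethyl acetal to (E)-1-(dimethylamino)pent-1-en-3-one F1, and KN(SiMe3)2 with tert-butyldimethylsilyl chloride converts this into (1E,3Z)-3-[(tert-butyldimethylsilyl)oxy]-N,N-dimethylpenta-1,3-dien-1-amine F2. F2 should add to 19 at 60–80 °C with the same regiochemistry and facial sense to give the amino silyl enol ether cycloadduct F3. HF·pyridine then cleaves the silyl enol ether and eliminates dimethylamine to the ring A enone F4 (C-1 ketone, C-2=C-3), and conjugate reduction with [(Ph3P)CuH]6 gives 23.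

Step 16. The autoxidation may go astray through enolisation toward the methylene C-2 instead of the methine C-10, through over-oxidation, or through base-induced retro-Michael opening of the 1,5-dicarbonyl array. The fallback sets out from 23 and comes back at 24 by a Rubottom oxidation. 23 is converted with Me3SiCl, NaI and Et3N in MeCN (equilibrating conditions) into the more substituted trimethylsilyl enol ether F5 (C-1=C-10). This is epoxidised on the convex face with dimethyldioxirane at −78 °C, where the enol ether reacts far faster than the other alkenes, and mild acidic work-up opens the silyloxy epoxide to 24.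

Step 17. Condensation may stall at the hindered carbonyl flanked by the fully substituted carbinol carbon, and forcing it invites acyloin rearrangement or loss of the dioxolane. The fallback sets out from 24 and comes back at 27 by radical deoxygenation. NaBH4 in MeOH at 0 °C reduces 24 to the ring A diol F6. Phenyl chlorothionoformate with pyridine acylates only the secondary hydroxyl to give the O-phenyl thiocarbonate F7. Bu3SnH with azobisisobutyronitrile in toluene at 90 °C (Barton–McCombie) then removes it to give 27.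

**Further compounds**
F1 | step 15 | (E)-1-(dimethylamino)pent-1-en-3-one | CCC(=O)/C=C/N(C)C
F2 | step 15 | (1E,3Z)-3-[(tert-butyldimethylsilyl)oxy]-N,N-dimethylpenta-1,3-dien-1-amine | C/C=C(\O[Si](C)(C)C(C)(C)C)/C=C/N(C)C
F3 | step 15 | amino silyl enol ether cycloadduct of 19 and F2 | C=C1[C@@H]2C=CC5(OCCO5)[C@@](C[C@H]3OC(=O)[C@]4(C)C(N(C)C)C=C(O[Si](C)(C)C(C)(C)C)[C@H](C)[C@H]34)(C2)[C@@H]1OC(C)=O
F4 | step 15 | ring A enone (C-1 ketone, C-2=C-3) | C=C1[C@@H]2C=CC5(OCCO5)[C@@](C[C@H]3OC(=O)[C@]4(C)C=CC(=O)[C@H](C)[C@H]34)(C2)[C@@H]1OC(C)=O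
F5 | step 16 | trimethylsilyl enol ether (C-1=C-10) of 23 | C=C1[C@@H]2C=CC5(OCCO5)[C@@](C[C@H]3OC(=O)[C@]4(C)CCC(O[Si](C)(C)C)=C(C)[C@H]34)(C2)[C@@H]1OC(C)=O
F6 | step 17 | ring A diol from 24 (C-1 carbinol) | C=C1[C@@H]2C=CC5(OCCO5)[C@@](C[C@H]3OC(=O)[C@]4(C)CCC(O)[C@@](C)(O)[C@H]34)(C2)[C@@H]1OC(C)=O
F7 | step 17 | O-phenyl thiocarbonate of F6 at the secondary hydroxyl | C=C1[C@@H]2C=CC5(OCCO5)[C@@](C[C@H]3OC(=O)[C@]4(C)CCC(OC(=S)Oc6ccccc6)[C@@](C)(O)[C@H]34)(C2)[C@@H]1OC(C)=O
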